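Sunday's run stood at 6.00 min with less complex with one exchanged than Friday's, 12.2% against 14.3%, although Sunday's had more starting complex and the same incoming ligand.

| setting | Friday's | Sunday's | flask |
|---|---|---|---|
| starting complex | 12 mM | 17 mM | 23 mM |
| incoming ligand | 11 mM | 11 mM | 11.0 mM |
| remark | run made earlier | run made earlier |  |
| time |  |  | 6.0 min |

| run | time / min | complex with one exchanged / % | complex with two exchanged / % | starting complex / % |
|---|---|---|---|---|
| Friday's | 0.500 | 4.6 | 1.9 | 95.7 |
| Friday's | 0.667 | 4.9 | 0 | 95.0 |
| Friday's | 1.00 | 6.4 | 1.3 | 90.7 |
| Friday's | 1.50 | 10.1 | 3.1 | 87.8 |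
| Friday's | 2.50 | 13.6 | 3.2 | 81.6 |
| Friday's | 4.00 | 14.2 | 6.8 | 74.7 |
| Friday's | 6.00 | 14.3 | 10.6 | 69.2 |
| Sunday's | 0.833 | 6.3 | 2.0 | 92.8 |
| Sunday's | 1.50 | 8.2 | 2.7 | 89.0 |
| Sunday's | 2.50 | 13.1 | 4.8 | 85.0 |
| Sunday's | 3.00 | 12.5 | 4.1 | 82.6 |
| Sunday's | 4.00 | 11.8 | 5.3 | 77.5 |
| Sunday's | 5.00 | 13.5 | 7.5 | 75.5 |
| Sunday's | 6.00 | 12.2 | 7.7 | 73.6 |

(standard deviation of a reading: 1 percentage point)

- the earlier runs were read with a standard deviation of 1 percentage point

1. equivalents of incoming ligand to starting complex, everything else as given, that leave most complex with one exchanged at 6.0 min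
2. the amount of complex with one exchanged then, in percent of the starting complex charged
3. the amount of complex with one exchanged with the amounts as given

Turn the question round, and ask what would have to be true for the ligand charge to be what holds this amount down. Every complex with one exchanged has taken up one incoming ligand, and in your flask [incoming ligand] is charged lower than [starting complex], which makes it the limiting reagent on paper. So take [incoming ligand]/[starting complex] as charged, in percent of the starting complex, and call it the ligand ceiling, 47.8% for this flask. For the ligand charge to be the bound, readings would have to lie near their ceiling.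

The last readings of both runs lie below their ceilings. Friday's last reading fills 15.6% of a ceiling of 91.7%, and Sunday's fills 18.9% of 64.7%. Carrying that rise on in step with [starting complex], I reckon a filled share of 22.8% for your flask, which gives 10.9% as an estimate that carries the scatter of the readings. Friday's run had the higher ratio and the higher last reading, so I expect the best recipe for your flask above its present ratio.

The forecast says 12.5% for the amounts as given, and a best of 15.5% at 0.9 equiv, adding “The optimum is broad”; its 12.5% stands above my reckoning.

The flask gives 12.1%, and its best is 22.1% at 2.81 equiv, higher than the forecast's equivalents.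

complex with one exchanged + incoming ligand ⇌ leaving ligand + complex with two exchanged (K = 0.950, k = 0.408 M⁻¹ s⁻¹); starting complex + incoming ligand ⇌ leaving ligand + complex with one exchanged (K = 0.493, k = 0.137 M⁻¹ s⁻¹); complex with one exchanged → side product (k = 0.00159 s⁻¹) At 6.00 min the flask still holds 39% of its incoming ligand unbound. Its 12.1% fills a quarter of the ligand ceiling of 47.8%. The neighbouring flask with 9.2 mM of starting complex has a ligand ceiling of 120%, more than the whole of its starting complex, and its 14.7% fills 12.3% of that.

(The readings are calculated with constants of no real substance, and the scatter is random.)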